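## Retrosynthetic overview

1. The p-quinone, the only ring, is cut into two O=C–C=C halves across two acyl–alkenyl bonds: the bond from the carbonyl flanked by two methyl-bearing carbons to the methyl-bearing carbon next to the side chain, and the bond from the other carbonyl to its methyl-bearing neighbour. Both should form in one rhodium-catalysed [3+3] annulation of 2,3-dimethylcyclopropenone with a β-boryl enoate, directly at the quinone oxidation level.
2. Enabling feature: the quinone ring is a head-to-tail pair of two O=C–C=C units. The unit O=C–C(CH3)=C(CH3) has the same substituent on both alkene carbons, so it is a latent C2v-symmetric, strained cyclopropenone whose two ring C–C(=O) bonds are equivalent. The other unit, O=C–C(side chain)=C(CH3), is an α-alkylated acetoacetate in disguise.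
3. β-Boryl enoate: methyl acetoacetate plus the C20 iodide, then (Z)-enol triflate, then Miyaura borylation.
4. C20 iodide: natural phytol supplies the two CH(CH3) centres; Sharpless epoxidation sets the tertiary carbinol centre; Red-Al opening, iodination and TES protection follow.
5. Ring order: no ring exists until step 9, where the quinone ring is closed; step 10 only removes the silyl group.

Key step: step 9

Assumption: natural (2E,7R,11R)-phytol of high geometric and optical purity is taken as the commercial chiral-pool starting material.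

## Route

Step 1
Reactants: 1 (2E,7R,11R)-3,7,11,15-tetramethylhexadec-2-en-1-ol (natural phytol)
Product: 2 [(2R,3R)-3-methyl-3-[(4R,8R)-4,8,12-trimethyltridecyl]oxiran-2-yl]methanol
Conditions: Ti(OiPr)4 (10 mol %), D-(−)-diethyl tartrate (12 mol %), t-BuOOH, 4 Å MS, CH2Cl2, −20 °C
Reagents that add atoms: tert-butyl hydroperoxide, CC(C)(C)OO
Why: Sharpless asymmetric epoxidation of the (E)-trisubstituted allylic alcohol, in which the D-(−)-tartrate/titanium catalyst delivers oxygen to the face that gives the (2R,3R)-epoxide and so sets the quaternary C3 centre that becomes the tertiary carbinol, the remote (7R,11R) centres being untouched.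

Step 2
Reactants: 2 [(2R,3R)-3-methyl-3-[(4R,8R)-4,8,12-trimethyltridecyl]oxiran-2-yl]methanol
Product: 3 (3R,7R,11R)-3,7,11,15-tetramethylhexadecane-1,3-diol
Conditions: NaAlH2(OCH2CH2OCH3)2 (Red-Al), THF, 0 °C to rt; aq. potassium sodium tartrate
Reagents that add atoms: none
Why: Hydroxyl-directed reductive opening of a 2,3-epoxy alcohol, in which the alkoxyaluminate delivers hydride intramolecularly to the less substituted C2, so that the 1,3-diol forms and the C3–O bond, hence the (R) configuration, is retained.

Step 3
Reactants: 3 (3R,7R,11R)-3,7,11,15-tetramethylhexadecane-1,3-diol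
Product: 4 (3R,7R,11R)-1-iodo-3,7,11,15-tetramethylhexadecan-3-ol
Conditions: I2, PPh3, imidazole, CH2Cl2, 0 °C to rt
Reagents that add atoms: iodine, II
Why: Appel-type iodination converts only the primary alcohol, because the hindered tertiary alcohol does not form an alkoxyphosphonium ion that iodide can displace, and no stereocentre is touched.

Step 4
Reactants: 4 (3R,7R,11R)-1-iodo-3,7,11,15-tetramethylhexadecan-3-ol
Product: 5 triethyl{[(3R,7R,11R)-1-iodo-3,7,11,15-tetramethylhexadecan-3-yl]oxy}silane
Conditions: Et3SiOTf, 2,6-lutidine, CH2Cl2, −78 to 0 °C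
Reagents that add atoms: triethylsilyl trifluoromethanesulfonate, CC[Si](CC)(CC)OS(=O)(=O)C(F)(F)F
Why: Silylation with a silyl triflate and a hindered pyridine base is the standard protection of a tertiary alcohol, and the ether prevents hemiketal formation with the ketone of 7 and alkoxide interference in steps 5 to 9.

Step 5
Reactants: 5 triethyl{[(3R,7R,11R)-1-iodo-3,7,11,15-tetramethylhexadecan-3-yl]oxy}silane; 6 methyl acetoacetate (methyl 3-oxobutanoate)
Product: 7 methyl (5R,9R,13R)-2-acetyl-5,9,13,17-tetramethyl-5-(triethylsilyloxy)octadecanoate (both C2 epimers)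
Conditions: NaH, 6 (3 equiv), THF/DMF, 0 to 60 °C
Reagents that add atoms: none
Why: Acetoacetic ester C-alkylation of the sodium enolate with an unhindered primary iodide, with excess enolate to suppress dialkylation; the new C2 centre forms as both epimers, which is immaterial because it becomes sp2 in step 6.

Step 6
Reactants: 7 methyl (5R,9R,13R)-2-acetyl-5,9,13,17-tetramethyl-5-(triethylsilyloxy)octadecanoate
Product: 8 methyl (2Z,5R,9R,13R)-5,9,13,17-tetramethyl-5-(triethylsilyloxy)-2-[1-(trifluoromethylsulfonyloxy)ethylidene]octadecanoate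
Conditions: Tf2O, sat. aq. LiOH, toluene, 5 °C
Reagents that add atoms: trifluoromethanesulfonic anhydride, O=S(=O)(OS(=O)(=O)C(F)(F)F)C(F)(F)F
Why: O-triflation of the lithium-chelated (Z)-enolate of the β-keto ester under biphasic Schotten–Baumann-type conditions, in which chelation of lithium between the two carbonyl oxygens fixes the geometry so that the triflate ends up cis to the ester, as the ring closure of step 9 requires.

Step 7
Reactants: 8 methyl (2Z,5R,9R,13R)-5,9,13,17-tetramethyl-5-(triethylsilyloxy)-2-[1-(trifluoromethylsulfonyloxy)ethylidene]octadecanoate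
Product: 9 methyl (2E,5R,9R,13R)-5,9,13,17-tetramethyl-2-[1-(4,4,5,5-tetramethyl-1,3,2-dioxaborolan-2-yl)ethylidene]-5-(triethylsilyloxy)octadecanoate (boron cis to the ester)
Conditions: PdCl2(PPh3)2 (3 mol %), PPh3, B2pin2, KOPh, toluene, 50 °C
Reagents that add atoms: bis(pinacolato)diboron, CC1(C)OB(OC1(C)C)B1OC(C)(C)C(C)(C)O1
Why: Miyaura borylation of an alkenyl triflate (oxidative addition to zerovalent palladium, transmetalation from the diboron through a phenoxo–palladium species, reductive elimination) proceeds with retention of alkene geometry and is a known reaction of β-triflyloxy enoates.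

Step 8
Reactants: 10 but-2-yne
Product: 12 2,3-dimethylcycloprop-2-en-1-one, via 3,3-difluoro-1,2-dimethylcyclopropene 11 (not isolated)
Conditions: TMSCF3, NaI (initiator), THF, sealed tube, 110 °C; then H2O, silica gel, rt
Reagents that add atoms: trimethyl(trifluoromethyl)silane, C[Si](C)(C)C(F)(F)F; water, O
Why: [2+1] cycloaddition of difluorocarbene, released from TMSCF3 by iodide initiation, to the internal alkyne gives the gem-difluorocyclopropene, whose hydrolysis through the fluorocyclopropenylium ion gives the cyclopropenone, both being established reactions of dialkylalkynes.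

Step 9
Reactants: 9 methyl (2E,5R,9R,13R)-5,9,13,17-tetramethyl-2-[1-(4,4,5,5-tetramethyl-1,3,2-dioxaborolan-2-yl)ethylidene]-5-(triethylsilyloxy)octadecanoate; 12 2,3-dimethylcycloprop-2-en-1-one
Product: 16 2,3,5-trimethyl-6-[(3R,7R,11R)-3,7,11,15-tetramethyl-3-(triethylsilyloxy)hexadecyl]cyclohexa-2,5-diene-1,4-dione, via alkenylrhodium 13 (not isolated), via rhodium cyclopropenolate 14 (not isolated), via ring-opened alkenylrhodium 15 (not isolated)
Conditions: [Rh(OH)(cod)]2 (5 mol %), 12 (2 equiv), 1,4-dioxane, 4 Å MS, 60 °C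
Reagents that add atoms: none
Why: Proposed new method: boron-to-rhodium transmetalation of 9 should give the ester-chelated alkenyl complex of monovalent rhodium 13, which adds across the C=O group of 12 (first new bond, cyclopropenone carbonyl carbon to the methyl-bearing alkenyl carbon) to give cyclopropenolate 14; strain-driven β-carbon elimination then opens the three-membered ring to the cis-β-acylalkenylrhodium 15, which attacks the cis methyl ester (second new bond) and expels Rh–OCH3, which re-enters the cycle by transmetalation with 9. The closest known reaction types are the rhodium-catalysed addition/ring-opening of organoboron reagents with cyclobutanones, the rhodium-catalysed ring-opening acylation of aryl C–H bonds with cyclopropenones, and the intramolecular acylation of alkenylrhodium species by esters; their merger into a [3+3] quinone annulation is the untested part. The quinone ring closes by a 6-exo-trig addition–elimination at the ester carbonyl. No stereocentre is formed, and the three side-chain stereocentres are remote and untouched. The step needs 1,2-addition to the C=O group rather than insertion into the C=C bond, which the exposed Lewis-basic carbonyl and the fully substituted ring alkene should secure; it also needs ester and rhodium on the same side of the alkene, which the geometry fixed in step 6 provides. No regiochemical question arises because the two C–C(=O) bonds of 12 are equivalent, and cross-selectivity is built in because only 9 carries boron and only 12 carries ring strain.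

Step 10
Reactants: 16 2,3,5-trimethyl-6-[(3R,7R,11R)-3,7,11,15-tetramethyl-3-(triethylsilyloxy)hexadecyl]cyclohexa-2,5-diene-1,4-dione
Product: 17 2-[(3R,7R,11R)-3-hydroxy-3,7,11,15-tetramethylhexadecyl]-3,5,6-trimethylcyclohexa-2,5-diene-1,4-dione (tocopherylquinone)
Conditions: HF·pyridine, THF, 0 °C to rt
Reagents that add atoms: none
Why: Fluoride-mediated cleavage of the tertiary triethylsilyl ether under weakly acidic, non-reducing conditions should leave the quinone and the C–O bond of the carbinol stereocentre untouched.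

## Compound list

1 | (2E,7R,11R)-3,7,11,15-tetramethylhexadec-2-en-1-ol (natural phytol) | OC/C=C(\C)CCC[C@H](C)CCC[C@H](C)CCCC(C)C | starting material
2 | [(2R,3R)-3-methyl-3-[(4R,8R)-4,8,12-trimethyltridecyl]oxiran-2-yl]methanol | OC[C@H]1O[C@]1(C)CCC[C@H](C)CCC[C@H](C)CCCC(C)C | intermediate
3 | (3R,7R,11R)-3,7,11,15-tetramethylhexadecane-1,3-diol | OCC[C@](C)(O)CCC[C@H](C)CCC[C@H](C)CCCC(C)C | intermediate
4 | (3R,7R,11R)-1-iodo-3,7,11,15-tetramethylhexadecan-3-ol | ICC[C@](C)(O)CCC[C@H](C)CCC[C@H](C)CCCC(C)C | intermediate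
5 | triethyl{[(3R,7R,11R)-1-iodo-3,7,11,15-tetramethylhexadecan-3-yl]oxy}silane | ICC[C@](C)(O[Si](CC)(CC)CC)CCC[C@H](C)CCC[C@H](C)CCCC(C)C | intermediate
6 | methyl acetoacetate | COC(=O)CC(C)=O | starting material
7 | methyl (5R,9R,13R)-2-acetyl-5,9,13,17-tetramethyl-5-(triethylsilyloxy)octadecanoate (C2 epimers) | COC(=O)C(CC[C@](C)(O[Si](CC)(CC)CC)CCC[C@H](C)CCC[C@H](C)CCCC(C)C)C(C)=O | intermediate
8 | methyl (2Z,5R,9R,13R)-5,9,13,17-tetramethyl-5-(triethylsilyloxy)-2-[1-(trifluoromethylsulfonyloxy)ethylidene]octadecanoate | COC(=O)C(/CC[C@](C)(O[Si](CC)(CC)CC)CCC[C@H](C)CCC[C@H](C)CCCC(C)C)=C(/C)OS(=O)(=O)C(F)(F)F | intermediate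
9 | methyl (2E,5R,9R,13R)-5,9,13,17-tetramethyl-2-[1-(4,4,5,5-tetramethyl-1,3,2-dioxaborolan-2-yl)ethylidene]-5-(triethylsilyloxy)octadecanoate | COC(=O)C(/CC[C@](C)(O[Si](CC)(CC)CC)CCC[C@H](C)CCC[C@H](C)CCCC(C)C)=C(/C)B1OC(C)(C)C(C)(C)O1 | intermediate
10 | but-2-yne | CC#CC | starting material
11 | 3,3-difluoro-1,2-dimethylcyclopropene | CC1=C(C)C1(F)F | intermediate
12 | 2,3-dimethylcycloprop-2-en-1-one | CC1=C(C)C1=O | intermediate
13 | alkenylrhodium: (cod)Rh on the former boron-bearing carbon of 9 | COC(=O)C(/CC[C@](C)(O[Si](CC)(CC)CC)CCC[C@H](C)CCC[C@H](C)CCCC(C)C)=C(/C)[Rh].C1=CCCC=CCC1 | intermediate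
14 | rhodium cyclopropenolate: (cod)Rh alkoxide of the 1-alkenyl-2,3-dimethylcycloprop-2-en-1-ol | COC(=O)C(/CC[C@](C)(O[Si](CC)(CC)CC)CCC[C@H](C)CCC[C@H](C)CCCC(C)C)=C(/C)C1(O[Rh])C(C)=C1C.C1=CCCC=CCC1 | intermediate
15 | ring-opened alkenylrhodium: (cod)Rh on the terminal alkenyl carbon of the cross-conjugated dienone ester, cis to the ketone | COC(=O)C(/CC[C@](C)(O[Si](CC)(CC)CC)CCC[C@H](C)CCC[C@H](C)CCCC(C)C)=C(/C)C(=O)/C(C)=C(/C)[Rh].C1=CCCC=CCC1 | intermediate
16 | 2,3,5-trimethyl-6-[(3R,7R,11R)-3,7,11,15-tetramethyl-3-(triethylsilyloxy)hexadecyl]cyclohexa-2,5-diene-1,4-dione | CC1=C(C)C(=O)C(CC[C@](C)(O[Si](CC)(CC)CC)CCC[C@H](C)CCC[C@H](C)CCCC(C)C)=C(C)C1=O | intermediate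
17 | 2-[(3R,7R,11R)-3-hydroxy-3,7,11,15-tetramethylhexadecyl]-3,5,6-trimethylcyclohexa-2,5-diene-1,4-dione (tocopherylquinone) | CC1=C(C)C(=O)C(CC[C@](C)(O)CCC[C@H](C)CCC[C@H](C)CCCC(C)C)=C(C)C1=O | target

## Step count and risks

Total step count: 10. Longest linear sequence: 9 steps (steps 1 to 7, 9 and 10, from phytol).

**Step 9 (proposed new method).** What may go wrong: protodemetalation of alkenylrhodium 13 before it adds to the carbonyl group; insertion into the C=C bond or decarbonylation of 12; slow boron-to-rhodium transmetalation at the hindered, chelated alkenylboronate; reduction of the product quinone by a rhodium hydride formed from the methoxide. The fallback uses known chemistry, sets out from 5 and returns at 16; the quinone ring is then brought in as an arene instead of being built. 1-Bromo-2,5-dimethoxy-3,4,6-trimethylbenzene F1 is converted with Mg in THF into (2,5-dimethoxy-3,4,6-trimethylphenyl)magnesium bromide F2. F2 is alkylated with iodide 5 under Li2CuCl4 catalysis (THF, −20 to 0 °C) to give the hydroquinone dimethyl ether triethyl{[(3R,7R,11R)-1-(2,5-dimethoxy-3,4,6-trimethylphenyl)-3,7,11,15-tetramethylhexadecan-3-yl]oxy}silane F3. Oxidative demethylation of F3 with (NH4)2Ce(NO3)6 (MeCN/H2O, 0 °C, short contact to keep the silyl ether) should give 16.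

**Step 7.** What may go wrong: slow oxidative addition at the tetrasubstituted alkenyl triflate, displacement of triflate by phenoxide through conjugate addition–elimination, and loss of alkene geometry. The fallback sets out from 8 and returns at 16. Base-free stannylation of 8 with (CH3)3SnSn(CH3)3, Pd(PPh3)4 and LiCl in dioxane should give methyl (2Z,5R,9R,13R)-5,9,13,17-tetramethyl-5-(triethylsilyloxy)-2-[1-(trimethylstannyl)ethylidene]octadecanoate F4. F4 replaces 9 in the annulation with 12 ([Rh(cod)(MeCN)2]BF4, THF, 60 °C), with tin-to-rhodium transmetalation taking the place of boron-to-rhodium transmetalation.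

**Step 6.** What may go wrong: erosion of enolate geometry during triflation of the bulky α-alkylated keto ester; the isomer with triflate trans to the ester cannot close the ring in step 9. The fallback sets out from 5 and 10 and returns at 16. The roles of the two halves are exchanged, so that no tetrasubstituted alkene geometry has to be set on the C20 fragment.
- Iodide 5 is alkylated with 1-propynyllithium (THF/DMPU) to give triethyl{[(6R,10R,14R)-6,10,14,18-tetramethylnonadec-2-yn-6-yl]oxy}silane F5.
- TMSCF3/NaI and then wet silica gel convert F5, through the difluorocyclopropene F6, into 2-methyl-3-[(3R,7R,11R)-3,7,11,15-tetramethyl-3-(triethylsilyloxy)hexadecyl]cycloprop-2-en-1-one F7.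
- Copper-catalysed boracarboxylation of but-2-yne 10 (B2pin2, CO2, LiOtBu, (IPr)CuCl, THF) gives lithium (2E)-2-methyl-3-(4,4,5,5-tetramethyl-1,3,2-dioxaborolan-2-yl)but-2-enoate F8. Syn addition across the symmetric alkyne guarantees boron cis to the carboxylate.
- CH3I converts F8 into the methyl ester F9.
- Annulation of F9 with F7 under the conditions of step 9 should give 16, because a trimethyl-monoalkyl quinone has only one constitution whichever C–C(=O) bond of F7 opens.

## Further compounds

F1 | step 9 | 1-bromo-2,5-dimethoxy-3,4,6-trimethylbenzene | COc1c(C)c(C)c(OC)c(C)c1Br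
F2 | step 9 | (2,5-dimethoxy-3,4,6-trimethylphenyl)magnesium bromide | COc1c(C)c(C)c(OC)c(C)c1[Mg]Br
F3 | step 9 | triethyl{[(3R,7R,11R)-1-(2,5-dimethoxy-3,4,6-trimethylphenyl)-3,7,11,15-tetramethylhexadecan-3-yl]oxy}silane | COc1c(C)c(C)c(OC)c(C)c1CC[C@](C)(O[Si](CC)(CC)CC)CCC[C@H](C)CCC[C@H](C)CCCC(C)C
F4 | step 7 | methyl (2Z,5R,9R,13R)-5,9,13,17-tetramethyl-5-(triethylsilyloxy)-2-[1-(trimethylstannyl)ethylidene]octadecanoate | COC(=O)C(/CC[C@](C)(O[Si](CC)(CC)CC)CCC[C@H](C)CCC[C@H](C)CCCC(C)C)=C(/C)[Sn](C)(C)C
F5 | step 6 | triethyl{[(6R,10R,14R)-6,10,14,18-tetramethylnonadec-2-yn-6-yl]oxy}silane | CC#CCC[C@](C)(O[Si](CC)(CC)CC)CCC[C@H](C)CCC[C@H](C)CCCC(C)C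
F6 | step 6 | triethyl{[(3R,7R,11R)-1-(3,3-difluoro-2-methylcycloprop-1-en-1-yl)-3,7,11,15-tetramethylhexadecan-3-yl]oxy}silane | CC1=C(CC[C@](C)(O[Si](CC)(CC)CC)CCC[C@H](C)CCC[C@H](C)CCCC(C)C)C1(F)F
F7 | step 6 | 2-methyl-3-[(3R,7R,11R)-3,7,11,15-tetramethyl-3-(triethylsilyloxy)hexadecyl]cycloprop-2-en-1-one | CC1=C(CC[C@](C)(O[Si](CC)(CC)CC)CCC[C@H](C)CCC[C@H](C)CCCC(C)C)C1=O
F8 | step 6 | lithium (2E)-2-methyl-3-(4,4,5,5-tetramethyl-1,3,2-dioxaborolan-2-yl)but-2-enoate | [Li+].[O-]C(=O)/C(C)=C(/C)B1OC(C)(C)C(C)(C)O1
F9 | step 6 | methyl (2E)-2-methyl-3-(4,4,5,5-tetramethyl-1,3,2-dioxaborolan-2-yl)but-2-enoate | COC(=O)/C(C)=C(/C)B1OC(C)(C)C(C)(C)O1
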